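**Retrosynthetic overview**
1. The C9 tiglate and the C8 (2R)-2-methylbutanoate go on last, onto the cis-8,9-diol. That diol travels as an acetonide whose two stereocentres (C8, C9) are bought with D-mannose. The C6 CH2 comes from a temporary C6 carbinol by radical deoxygenation.
2. Key disconnection C6–C7 (ring B, closed last): a carbonyl-ene reaction between a C5-formyl group and a 2-methylprop-1-enyl arm on C8. The enabling feature is the array C6H2–C7H–C11(CH3)=C12H2 in ring B, with C6 sitting on the quaternary C5. Once C6 is raised to the aldehyde level this homoallylic unit is an ene retron, and the aldehyde cannot enolise.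
3. Ring A is closed first, in the same flask (bonds C3–C4 and C5–C10), by Diels–Alder reaction of tiglaldehyde (C4, C5, C6, C14, C15) with a 2-silyloxydiene (C1–C3, C10). The cis C4/C5 methyl pair beside the formyl-bearing quaternary carbon is the retron.
4. The diene comes from diacetone-D-mannose by Wittig reaction (C7=C11), glycol cleavage (C10 aldehyde), a second Wittig reaction (C1–C3) and O-silylation.
5. Stereochemical relay: C8/C9 (bought) → C10, C5, C4 (cycloaddition) → C7 (ene chair).

Key step: step 5

Remark: positions are given in eremophilane numbering (C2 ketone; C4 and C5 carry the methyl groups C15 and C14; C6 is the ring CH2 next to C5; C7 carries the isopropenyl group C11–C13; C8 and C9 carry the acyloxy groups; C10 is the ring-fusion CH). β is the face of the C5 methyl group. (2R)-2-Methylbutanoic acid is assumed to be purchasable as the single enantiomer.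

**Step 1**
Reactants: 1 2,3:5,6-di-O-isopropylidene-α-D-mannofuranose
Product: 2 open-chain alkenyl carbinol (R)-[(4R)-2,2-dimethyl-1,3-dioxolan-4-yl][(4S,5R)-2,2-dimethyl-5-(2-methylprop-1-en-1-yl)-1,3-dioxolan-4-yl]methanol
Conditions: i-PrPPh3I (3 equiv), n-BuLi (3 equiv), THF, 0 °C; then 1, 0 → 50 °C
Reagents that add atoms: isopropyltriphenylphosphonium iodide, CC(C)[P+](c1ccccc1)(c1ccccc1)c1ccccc1.[I-]
Why: Wittig olefination of the lactol through its open hydroxy-aldehyde form with a non-stabilised ylide installs the C7=C11 alkene; no stereocentre is formed and fast olefination should outrun epimerisation of the α-alkoxy aldehyde.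

**Step 2**
Reactants: 2 open-chain alkenyl carbinol
Product: 3 (4R,5R)-2,2-dimethyl-5-(2-methylprop-1-en-1-yl)-1,3-dioxolane-4-carbaldehyde (cis)
Conditions: H5IO6 (2.5 equiv), EtOAc, rt
Reagents that add atoms: none
Why: Periodic acid should hydrolyse the terminal dioxolane selectively and then cleave the resulting 1,2,3-triol twice (Malaprade glycol cleavage), so the former carbinol carbon becomes the C10 aldehyde while C8 and C9 stay untouched.

**Step 3**
Reactants: 3 cis-dioxolane aldehyde (used crude)
Product: 4 (3E)-4-[(4S,5R)-2,2-dimethyl-5-(2-methylprop-1-en-1-yl)-1,3-dioxolan-4-yl]but-3-en-2-one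
Conditions: Ph3P=CHC(O)CH3, CH2Cl2, rt
Reagents that add atoms: 1-(triphenyl-λ5-phosphanylidene)propan-2-one, CC(=O)C=P(c1ccccc1)(c1ccccc1)c1ccccc1
Why: Wittig reaction with a stabilised, weakly basic ylide should give the (E)-enone without epimerising the cis-dioxolane aldehyde.

**Step 4**
Reactants: 4 (E)-enone
Product: 5 tert-butyl({(3E)-4-[(4S,5R)-2,2-dimethyl-5-(2-methylprop-1-en-1-yl)-1,3-dioxolan-4-yl]buta-1,3-dien-2-yl}oxy)dimethylsilane
Conditions: TBSOTf, Et3N, CH2Cl2, −78 → 0 °C
Reagents that add atoms: tert-butyldimethylsilyl trifluoromethanesulfonate, CC(C)(C)[Si](C)(C)OS(=O)(=O)C(F)(F)F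
Why: Soft enolisation of the methyl ketone at CH3 followed by O-silylation gives the 2-silyloxy-1,3-diene, keeping the E double bond and all stereocentres.

**Step 5**
Reactants: 5 2-silyloxydiene; 6 (2E)-2-methylbut-2-enal (tiglaldehyde)
Product: 9 hydroxy ketone acetonide (4S,4aR,5S,6S,7R,8S,8aS)-5-hydroxy-7,8-(isopropylidenedioxy)-4,4a-dimethyl-6-(prop-1-en-2-yl)octahydronaphthalen-2(1H)-one, via cycloadduct aldehyde 7 (not isolated), via bicyclic silyl enol ether 8 (not isolated)
Conditions: 6 (1.5 equiv), Me2AlCl (2.5 equiv), CH2Cl2, −78 → 0 °C; aq. NaHCO3; then TBAF, AcOH, THF, 0 °C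
Reagents that add atoms: none
Why: Me2AlCl-bound 6 undergoes a formyl-endo [4+2] cycloaddition with diene 5 (bonds C3–C4 and C5–C10; the silyloxy group and the C10 substituent both steer the CH2 terminus to the β-carbon of the enal), and the aluminium-complexed, non-enolisable aldehyde of 7 is then attacked by the CH= carbon of the 2-methylprop-1-enyl arm while an allylic methyl hydrogen passes to oxygen, a carbonyl-ene reaction that forms the C6–C7 bond, closes ring B and writes the isopropenyl group; fluoride finally turns the silyl enol ether 8 into the C2 ketone. The closest known reaction types are the Lewis acid-promoted Diels–Alder reaction of 2-methyl-2-enals with 1-substituted 3-silyloxybutadienes and the citronellal-to-isopulegol cyclisation (intramolecular carbonyl-ene, type 1). Ring A is closed by intermolecular [4+2] cycloaddition, ring B by a six-membered ene closure in which the reacting alkene ends up exocyclic as the isopropenyl group. C4 and C5 follow from the E geometry of 6 (suprafacial addition, methyl groups cis), C10 follows relative to C5 from the endo rule (formyl cis to the dioxolanyl group, hence the cis ring fusion) and in absolute terms from the dioxolane (H9 eclipses the diene to minimise allylic strain and the dienophile adds anti to ring carbon C8 and its cis alkenyl arm), and C7 with the temporary C6 carbinol follows from a chair-like ene transition state in which the C5 methyl, O8 and the emerging isopropenyl group are equatorial. The step needs regio-, endo- and facial selectivity in the cycloaddition and a choice between two chairs in the ene stage; the push of the 2-silyloxy group, the small formyl group next to the bulky C10 substituent, the cis-fused dioxolane (which also holds the aldehyde and the alkene arm on one side) and the penalty of an axial C5 methyl plus O8 syn-axial to C1 in the other chair should secure them. Attack of the aldehyde on the silyl enol ether does not compete because it would need a four-membered ring.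

**Step 6**
Reactants: 9 hydroxy ketone acetonide
Product: 10 O-phenyl thionocarbonate of the C6 hydroxyl of 9
Conditions: PhOC(S)Cl, DMAP (3 equiv), MeCN, rt → 50 °C
Reagents that add atoms: O-phenyl chlorothionoformate, S=C(Cl)Oc1ccccc1
Why: Thioacylation of the hindered secondary C6 alcohol (first half of a Barton–McCombie deoxygenation) should leave ketone, acetonide and alkene untouched.

**Step 7**
Reactants: 10 C6 thionocarbonate
Product: 11 (4S,4aR,6R,7R,8S,8aS)-7,8-(isopropylidenedioxy)-4,4a-dimethyl-6-(prop-1-en-2-yl)octahydronaphthalen-2(1H)-one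
Conditions: Bu3SnH (5 equiv, 0.5 M), Et3B (cat.), air, toluene, rt
Reagents that add atoms: none
Why: Barton–McCombie radical deoxygenation, in which concentrated Bu3SnH at room temperature should trap the secondary C6 radical before it can add to the neighbouring isopropenyl group, so the temporary oxygen leaves and C6 becomes CH2 with C7 unchanged.

**Step 8**
Reactants: 11 ketone acetonide
Product: 12 (4S,4aR,6R,7R,8S,8aS)-7,8-dihydroxy-4,4a-dimethyl-6-(prop-1-en-2-yl)octahydronaphthalen-2(1H)-one
Conditions: AcOH/H2O (4:1), 50 °C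
Reagents that add atoms: none
Why: Acid-catalysed hydrolysis of the isopropylidene acetal should free the cis-8,9-diol while the ketone and the 1,1-disubstituted alkene survive.

**Step 9**
Reactants: 12 cis-diol; 13 (2R)-2-methylbutanoic acid
Product: 14 (4S,4aR,6R,7R,8S,8aS)-8-hydroxy-4,4a-dimethyl-7-{[(2R)-2-methylbutanoyl]oxy}-6-(prop-1-en-2-yl)octahydronaphthalen-2(1H)-one (C8 mono-ester)
Conditions: 13 (1.1 equiv), DCC, DMAP (cat.), CH2Cl2, 0 °C
Reagents that add atoms: none
Why: Steglich esterification should be site-selective for the equatorial C8 hydroxyl, because the axial C9 hydroxyl is syn-axial to C4, and carbodiimide activation at 0 °C should not touch the α-stereocentre of 13.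

**Step 10**
Reactants: 14 C8 mono-ester; 15 (2E)-2-methylbut-2-enoyl chloride (tigloyl chloride)
Product: 16 target, (4S,4aR,6R,7R,8S,8aS)-4,4a-dimethyl-7-{[(2R)-2-methylbutanoyl]oxy}-8-{[(2E)-2-methylbut-2-enoyl]oxy}-6-(prop-1-en-2-yl)octahydronaphthalen-2(1H)-one
Conditions: 15 (3 equiv), DMAP (cat.), pyridine, toluene, 80 °C
Reagents that add atoms: none
Why: DMAP-catalysed acylation through the acylpyridinium ion should esterify the remaining hindered axial C9 alcohol with the configurationally stable E acid chloride; pyridine instead of a trialkylamine avoids vinylketene formation and so deconjugation of the tiglate.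

**Compound list**
1 | 2,3:5,6-di-O-isopropylidene-α-D-mannofuranose | O[C@H]1O[C@H]([C@H]2COC(C)(C)O2)[C@@H]3OC(C)(C)O[C@H]13 | starting material
2 | (R)-[(4R)-2,2-dimethyl-1,3-dioxolan-4-yl][(4S,5R)-2,2-dimethyl-5-(2-methylprop-1-en-1-yl)-1,3-dioxolan-4-yl]methanol | CC(C)=C[C@H]1OC(C)(C)O[C@H]1[C@H](O)[C@H]2COC(C)(C)O2 | intermediate
3 | (4R,5R)-2,2-dimethyl-5-(2-methylprop-1-en-1-yl)-1,3-dioxolane-4-carbaldehyde | CC(C)=C[C@H]1OC(C)(C)O[C@H]1C=O | intermediate
4 | (3E)-4-[(4S,5R)-2,2-dimethyl-5-(2-methylprop-1-en-1-yl)-1,3-dioxolan-4-yl]but-3-en-2-one | CC(C)=C[C@H]1OC(C)(C)O[C@H]1/C=C/C(C)=O | intermediate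
5 | tert-butyl({(3E)-4-[(4S,5R)-2,2-dimethyl-5-(2-methylprop-1-en-1-yl)-1,3-dioxolan-4-yl]buta-1,3-dien-2-yl}oxy)dimethylsilane | CC(C)=C[C@H]1OC(C)(C)O[C@H]1/C=C/C(=C)O[Si](C)(C)C(C)(C)C | intermediate
6 | (2E)-2-methylbut-2-enal | C/C=C(\C)C=O | starting material
7 | (1R,2S,6S)-4-[(tert-butyldimethylsilyl)oxy]-2-[(4S,5R)-2,2-dimethyl-5-(2-methylprop-1-en-1-yl)-1,3-dioxolan-4-yl]-1,6-dimethylcyclohex-3-ene-1-carbaldehyde | CC(C)=C[C@H]1OC(C)(C)O[C@H]1[C@H]2C=C(O[Si](C)(C)C(C)(C)C)C[C@H](C)[C@@]2(C)C=O | intermediate
8 | (4S,4aR,5S,6S,7R,8S,8aS)-2-[(tert-butyldimethylsilyl)oxy]-7,8-(isopropylidenedioxy)-4,4a-dimethyl-6-(prop-1-en-2-yl)-3,4,4a,5,6,7,8,8a-octahydronaphthalen-5-ol | C=C(C)[C@H]1[C@H](O)[C@@]2(C)[C@H](C=C(O[Si](C)(C)C(C)(C)C)C[C@@H]2C)[C@@H]3OC(C)(C)O[C@H]13 | intermediate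
9 | (4S,4aR,5S,6S,7R,8S,8aS)-5-hydroxy-7,8-(isopropylidenedioxy)-4,4a-dimethyl-6-(prop-1-en-2-yl)octahydronaphthalen-2(1H)-one | C=C(C)[C@H]1[C@H](O)[C@@]2(C)[C@H](CC(=O)C[C@@H]2C)[C@@H]3OC(C)(C)O[C@H]13 | intermediate
10 | O-phenyl thionocarbonate of the 5-hydroxyl of 9 | C=C(C)[C@H]1[C@H](OC(=S)Oc4ccccc4)[C@@]2(C)[C@H](CC(=O)C[C@@H]2C)[C@@H]3OC(C)(C)O[C@H]13 | intermediate
11 | (4S,4aR,6R,7R,8S,8aS)-7,8-(isopropylidenedioxy)-4,4a-dimethyl-6-(prop-1-en-2-yl)octahydronaphthalen-2(1H)-one | C=C(C)[C@H]1C[C@@]2(C)[C@H](CC(=O)C[C@@H]2C)[C@@H]3OC(C)(C)O[C@H]13 | intermediate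
12 | (4S,4aR,6R,7R,8S,8aS)-7,8-dihydroxy-4,4a-dimethyl-6-(prop-1-en-2-yl)octahydronaphthalen-2(1H)-one | C=C(C)[C@H]1C[C@@]2(C)[C@H](CC(=O)C[C@@H]2C)[C@H](O)[C@@H]1O | intermediate
13 | (2R)-2-methylbutanoic acid | CC[C@@H](C)C(=O)O | starting material
14 | (4S,4aR,6R,7R,8S,8aS)-8-hydroxy-4,4a-dimethyl-7-{[(2R)-2-methylbutanoyl]oxy}-6-(prop-1-en-2-yl)octahydronaphthalen-2(1H)-one | C=C(C)[C@H]1C[C@@]2(C)[C@H](CC(=O)C[C@@H]2C)[C@H](O)[C@@H]1OC(=O)[C@H](C)CC | intermediate
15 | (2E)-2-methylbut-2-enoyl chloride | C/C=C(\C)C(Cl)=O | starting material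
16 | (4S,4aR,6R,7R,8S,8aS)-4,4a-dimethyl-7-{[(2R)-2-methylbutanoyl]oxy}-8-{[(2E)-2-methylbut-2-enoyl]oxy}-6-(prop-1-en-2-yl)octahydronaphthalen-2(1H)-one | C=C(C)[C@H]1C[C@@]2(C)[C@H](CC(=O)C[C@@H]2C)[C@H](OC(=O)/C(C)=C/C)[C@@H]1OC(=O)[C@H](C)CC | target

**Step count and risks**
Total step count: 10. Longest linear sequence: 10 steps (1 → 16).

Steps most likely to fail:

Step 5. The cycloaddition stage may show poor facial selectivity with respect to the dioxolane, and 1,2-addition of the silyl enol ether to the aldehyde may compete, so the domino could deliver diastereomer mixtures. The fallback sets out from 5 and 6 and rejoins the route at 9. It separates the two events and puts the cycloaddition under catalyst control. 5 and 6 are combined at −78 °C in CH2Cl2 with a catalytic amount of the α,α-diphenylprolinol-derived o-tolyl oxazaborolidine activated with HNTf2, in the enantiomeric form whose facial preference matches the approach anti to C8; this should give aldehyde 7, now isolated. A separate Me2AlCl-promoted carbonyl-ene reaction then closes ring B to 8, and TBAF/AcOH gives 9. This fallback makes no compound outside the list (F0).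

Step 7. The C6 radical may add to the adjacent isopropenyl group and reopen (a 1,2-alkenyl shift), or thioacylation of the very hindered carbinol in step 6 may be incomplete. The fallback sets out from 9 and rejoins the route at 12, removing the C6 oxygen by an ionic path. 9 is ketalised at C2 (ethylene glycol, PPTS, benzene, reflux) to the C2 ethylene ketal F1. Dess–Martin oxidation (NaHCO3, CH2Cl2) gives the C6 ketone F2, whose C7 centre can only equilibrate toward the desired equatorial isopropenyl group. Condensation with TsNHNH2 gives the C6 tosylhydrazone F3. Reduction with catecholborane followed by NaOAc (hydride addition to C=N, then loss of sulfinate and N2) should give the C6-methylene ketal acetonide F4. Aqueous acetic acid as in step 8 then cleaves both the ethylene ketal and the acetonide to give 12.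

Step 10. Acylation of the axial C9 hydroxyl may be so slow that base-mediated 1,2-acyl migration of the 2-methylbutanoate and scrambling of the two esters take over. The fallback sets out from 14 and rejoins the route at 16, building the tiglate on the oxygen by olefination. 14 is esterified with 2-(diethoxyphosphoryl)propanoic acid (DCC, DMAP, CH2Cl2, rt; a ketene-type acylating species that reaches hindered alcohols) to the C9 2-(diethoxyphosphoryl)propanoate F5. A Horner–Wadsworth–Emmons reaction with acetaldehyde (LiCl, DBU, MeCN, 0 °C) should then give the E-configured 2-methylbut-2-enoate 16.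

**Further compounds**
F0 | step 5 | none | none
F1 | step 7 | C2 ethylene ketal of 9 | C=C(C)[C@H]1[C@H](O)[C@@]2(C)[C@H](CC3(OCCO3)C[C@@H]2C)[C@@H]4OC(C)(C)O[C@H]14
F2 | step 7 | C6 ketone of F1 | C=C(C)[C@H]1C(=O)[C@@]2(C)[C@H](CC3(OCCO3)C[C@@H]2C)[C@@H]4OC(C)(C)O[C@H]14
F3 | step 7 | C6 p-toluenesulfonylhydrazone of F2 | C=C(C)[C@H]1C(=NNS(=O)(=O)c5ccc(C)cc5)[C@@]2(C)[C@H](CC3(OCCO3)C[C@@H]2C)[C@@H]4OC(C)(C)O[C@H]14
F4 | step 7 | C6-methylene ketal acetonide (C2 ethylene ketal of 11) | C=C(C)[C@H]1C[C@@]2(C)[C@H](CC3(OCCO3)C[C@@H]2C)[C@@H]4OC(C)(C)O[C@H]14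
F5 | step 10 | C9 2-(diethoxyphosphoryl)propanoate of 14 | C=C(C)[C@H]1C[C@@]2(C)[C@H](CC(=O)C[C@@H]2C)[C@H](OC(=O)C(C)P(=O)(OCC)OCC)[C@@H]1OC(=O)[C@H](C)CC
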